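## Retrosynthetic overview

1. Hanultarin ⇒ fluoride desilylation of its tris-TIPS ether ⇒ mono-esterification of C2-symmetric bis-TIPS (−)-secoisolariciresinol with TIPS-ferulic acid (the two CH2OH groups are homotopic, so there is no regiochemistry issue).
2. Diol ⇒ reductive ozonolysis of (3S,4S)-3,4-bis(arylmethyl)hexa-1,5-diene (each vinyl becomes CH2OH).
3. Diene ⇒ proposed new Pd-catalysed, B2pin2-mediated enantioselective reductive allyl–allyl homocoupling of an (E)-4-aryl-but-2-enyl tert-butyl carbonate; this forms the C8–C8′ bond and both stereocentres.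
4. Allylic carbonate ⇒ cross-metathesis of TIPS-eugenol with (Z)-but-2-ene-1,4-diyl bis(tert-butyl carbonate).
5. No rings are formed; the three arenes come intact from eugenol (twice) and ferulic acid.

Assumption: the target is the mono-(E)-ferulate of (2R,3R)-(−)-secoisolariciresinol, and the (S)-ligand in step 4 is assumed to give the (3S,4S)-diene; if the sense of induction is opposite, the (R)-ligand is used with no other change.

## Route

**Step 1**
Reactants: 1 eugenol (4-allyl-2-methoxyphenol)
Product: 2 triisopropyl[2-methoxy-4-(prop-2-en-1-yl)phenoxy]silane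
Conditions: TIPSCl (1.2 equiv), imidazole (2.5 equiv), DMF, rt
Reagents that add atoms: TIPSCl, CC(C)[Si](Cl)(C(C)C)C(C)C
Why: Standard imidazole-promoted phenol silylation; the aryl TIPS ether tolerates Ru, Pd/alkoxide, O3/NaBH4 and carbodiimide conditions and is later removed by fluoride without touching the cinnamate.

**Step 2**
Reactants: 3 (Z)-but-2-ene-1,4-diol
Product: 4 (Z)-but-2-ene-1,4-diyl di-tert-butyl bis(carbonate)
Conditions: Boc2O (2.5 equiv), Bu4NHSO4 (5 mol%), 30% aq NaOH/CH2Cl2, 0 °C to rt
Reagents that add atoms: Boc2O, CC(C)(C)OC(=O)OC(=O)OC(C)(C)C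
Why: Phase-transfer O-alkoxycarbonylation of two primary allylic alcohols; no stereocentre is involved and the alkene is untouched.

**Step 3**
Reactants: 2 TIPS-eugenol; 4 (Z)-bis-Boc carbonate (3 equiv)
Product: 5 tert-butyl (2E)-4-[3-methoxy-4-(triisopropylsilyloxy)phenyl]but-2-en-1-yl carbonate
Conditions: Grubbs II (3 mol%), 1,4-benzoquinone (10 mol%), CH2Cl2, 40 °C
Reagents that add atoms: none
Why: Olefin cross-metathesis of a type-I allylarene with an excess of a symmetric Z-1,4-disubstituted butene is thermodynamically E-selective; benzoquinone suppresses Ru–H isomerisation to the styrene, and residual Z isomer is harmless because both isomers converge on the same syn-π-allyl-Pd in step 4.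

**Step 4**
Reactants: 5 allylic carbonate (2 molecules)
Product: 6 (3S,4S)-3,4-bis{[3-methoxy-4-(triisopropylsilyloxy)phenyl]methyl}hexa-1,5-diene
Conditions: Pd2(dba)3 (2.5 mol%), (S)-MeO-furyl-BIPHEP (6 mol%), B2pin2 (0.52 equiv, slow addition), THF, 60 °C
Reagents that add atoms: none (B2pin2 is only the terminal reductant; no boron is retained)
Why: Proposed new method: a Pd/chiral-bisphosphine-catalysed, diboron-mediated enantio- and diastereoselective reductive homocoupling of an aliphatic allylic carbonate. Pd(0) ionises 5 (loss of CO2) to a syn-π-allyl-Pd tert-butoxide; alkoxide-activated B2pin2 borylates half of it to the linear (E)-allyl-Bpin, which transmetalates onto a second π-allyl-Pd to give a cis-bis(η1-allyl)Pd(P–P) bound through both CH2 termini; the small-bite-angle bisphosphine enforces inner-sphere 3,3′-reductive elimination through a chair-like transition state with both CH2Ar groups pseudo-equatorial, which joins the two substituted carbons (branched–branched), gives the C2-symmetric rather than meso diene (as a Cope chair does from E,E termini), and lets the C2-symmetric ligand select one enantiomeric chair, so both stereocentres are set here; the closest known reaction types are Pd-catalysed borylation of allylic carbonates with B2pin2 and Pd/biaryl-bisphosphine enantioselective allyl–allyl cross-coupling of preformed allylboronates with allylic electrophiles, and the untested part is the single-flask homodimerisation.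

**Step 5**
Reactants: 6 diene
Product: 7 (2R,3R)-2,3-bis{[3-methoxy-4-(triisopropylsilyloxy)phenyl]methyl}butane-1,4-diol
Conditions: O3, CH2Cl2/MeOH 3:1, −78 °C (Sudan Red 7B endpoint); then NaBH4 (6 equiv), −78 °C to rt
Reagents that add atoms: ozone, [O-][O+]=O
Why: Reductive ozonolysis: terminal vinyl groups react far faster than the silylated guaiacyl rings and the peroxidic intermediates are reduced in situ before the α-branched aldehydes can epimerise; no bond to a stereocentre is broken, and the descriptors change from S,S to R,R only because CIP priorities change.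

**Step 6**
Reactants: 8 (E)-ferulic acid
Product: 9 (2E)-3-[3-methoxy-4-(triisopropylsilyloxy)phenyl]prop-2-enoic acid
Conditions: TIPSCl (2.4 equiv), imidazole (5 equiv), DMF, rt; then K2CO3, MeOH/THF/H2O, 0 °C to rt; acidify to pH 4
Reagents that add atoms: TIPSCl, CC(C)[Si](Cl)(C(C)C)C(C)C
Why: Exhaustive silylation followed by selective hydrolysis of the much more labile silyl ester leaves the hindered aryl silyl ether and the E-alkene intact.

**Step 7**
Reactants: 7 diol (1.0 equiv); 9 TIPS-ferulic acid (0.85 equiv, syringe pump)
Product: 10 (2R,3R)-4-hydroxy-2,3-bis{[3-methoxy-4-(triisopropylsilyloxy)phenyl]methyl}butyl (2E)-3-[3-methoxy-4-(triisopropylsilyloxy)phenyl]prop-2-enoate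
Conditions: EDC·HCl (1.0 equiv), DMAP (0.1 equiv), CH2Cl2, 0 °C to rt; unreacted 7 recovered and recycled
Reagents that add atoms: none
Why: Steglich esterification of a primary alcohol; because 7 is C2-symmetric only mono- versus bis-acylation matters, which is controlled by sub-stoichiometric slow addition of the acid, and all phenols are masked.

**Step 8**
Reactants: 10 tris-TIPS monoester
Product: 11 hanultarin, (2R,3R)-4-hydroxy-2,3-bis[(4-hydroxy-3-methoxyphenyl)methyl]butyl (2E)-3-(4-hydroxy-3-methoxyphenyl)prop-2-enoate
Conditions: TBAF (3.6 equiv)/AcOH (3.6 equiv), THF, 0 °C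
Reagents that add atoms: none
Why: Fluoride cleavage of three aryl silyl ethers, buffered so the liberated phenoxides do not attack the cinnamate ester; a 1,4-acyl shift would be degenerate by C2 symmetry and no stereocentre is touched.

## Compound list

1 | eugenol | C=CCc1ccc(O)c(OC)c1 | starting material
2 | triisopropyl[2-methoxy-4-(prop-2-en-1-yl)phenoxy]silane | C=CCc1ccc(O[Si](C(C)C)(C(C)C)C(C)C)c(OC)c1 | intermediate
3 | (Z)-but-2-ene-1,4-diol | OC/C=C\CO | starting material
4 | (Z)-but-2-ene-1,4-diyl di-tert-butyl bis(carbonate) | CC(C)(C)OC(=O)OC/C=C\COC(=O)OC(C)(C)C | intermediate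
5 | tert-butyl (2E)-4-[3-methoxy-4-(triisopropylsilyloxy)phenyl]but-2-en-1-yl carbonate | CC(C)(C)OC(=O)OC/C=C/Cc1ccc(O[Si](C(C)C)(C(C)C)C(C)C)c(OC)c1 | intermediate
6 | (3S,4S)-3,4-bis{[3-methoxy-4-(triisopropylsilyloxy)phenyl]methyl}hexa-1,5-diene | C=C[C@H](Cc1ccc(O[Si](C(C)C)(C(C)C)C(C)C)c(OC)c1)[C@H](C=C)Cc1ccc(O[Si](C(C)C)(C(C)C)C(C)C)c(OC)c1 | intermediate
7 | (2R,3R)-2,3-bis{[3-methoxy-4-(triisopropylsilyloxy)phenyl]methyl}butane-1,4-diol | OC[C@H](Cc1ccc(O[Si](C(C)C)(C(C)C)C(C)C)c(OC)c1)[C@H](CO)Cc1ccc(O[Si](C(C)C)(C(C)C)C(C)C)c(OC)c1 | intermediate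
8 | (E)-ferulic acid | COc1cc(/C=C/C(=O)O)ccc1O | starting material
9 | (2E)-3-[3-methoxy-4-(triisopropylsilyloxy)phenyl]prop-2-enoic acid | COc1cc(/C=C/C(=O)O)ccc1O[Si](C(C)C)(C(C)C)C(C)C | intermediate
10 | tris-O-TIPS hanultarin | COc1cc(/C=C/C(=O)OC[C@H](Cc2ccc(O[Si](C(C)C)(C(C)C)C(C)C)c(OC)c2)[C@H](CO)Cc2ccc(O[Si](C(C)C)(C(C)C)C(C)C)c(OC)c2)ccc1O[Si](C(C)C)(C(C)C)C(C)C | intermediate
11 | hanultarin | COc1cc(/C=C/C(=O)OC[C@H](Cc2ccc(O)c(OC)c2)[C@H](CO)Cc2ccc(O)c(OC)c2)ccc1O | target

## Summary

Total steps: 8. Longest linear sequence: 6 (steps 1, 3, 4, 5, 7, 8).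

Steps most likely to fail:

- **Step 4 (proposed new reductive allyl–allyl homocoupling).** Risks are the dl/meso ratio, the ee, linear coupling, and alkoxide-induced elimination of the π-allyl to the aryl-butadiene. Fallback (known chemistry): TIPS-protect commercial dihydroferulic acid and attach it to (S)-4-isopropyl-oxazolidin-2-one. Oxidative homocoupling of the enolate (LDA, then TiCl4, −78 °C) gives the (R,R)-2,3-bis(arylmethyl)succinyl bis-imide, and LiBH4 reduction gives diol 7 directly. This replaces steps 2–5.
- **Step 7 (statistical mono-esterification).** The risk is bis-ester formation and low conversion to 10. Fallback: convert 7 to its seven-membered cyclic sulfate (SOCl2/Et3N; then cat. RuCl3/NaIO4). Open it once with the caesium salt of 9 in DMF; the resulting sulfate monoanion cannot be displaced again. Hydrolyse the sulfate monoester (cat. H2SO4, wet THF) to 10.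
- **Step 3 (cross-metathesis).** Risks are isomerisation of the electron-rich allylarene to the styrene, homodimer formation and separation from excess 4. Fallback: form the aryl Grignard from TIPS-protected 4-bromo-2-methoxyphenol and open butadiene monoepoxide in a Cu-catalysed SN2′ reaction to give (E)-4-aryl-but-2-en-1-ol. Boc2O then gives 5.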